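The target is cut at the methylene bridge into an (R)-geranylated acetylfilicinic acid and 8-butyryl-5,7-dihydroxy-2,2-dimethyl-2H-chromene. Everything rests on building the pyran ring of that chromene (O1, C2, C3, C4, fused at C4a–C8a) so that O1 sits on C8a, beside the butyryl-bearing C8. One operation does this: prenal condenses with a free phloroglucinol carbon and the resulting dienone closes by oxa-6π electrocyclisation, forming C4–C4a and O1–C2. The precursor is mirror-symmetric 2,6-dihydroxy-4-(methoxymethoxy)butyrophenone, whose capped para oxygen leaves only the two equivalent oxygens next to the acyl carbon for ring closure. The quaternary stereocentre is set separately by catalytic dearomative geranylation, and the halves are joined through a phenolic Mannich base.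

Key step: step 3

Remark: the quaternary carbon is R in the enol form in which the target is drawn, and every β-triketone below is written in that same enol form; chromene locants (O1 to C8a) are used for the bicyclic half.

Step 1
Reactants: 1 phloroglucinol (benzene-1,3,5-triol)
Product: 2 2,4,6-trihydroxybutyrophenone (1-(2,4,6-trihydroxyphenyl)butan-1-one)
Conditions: n-PrCOCl (1.05 equiv), AlCl3 (3.5 equiv), PhNO2–CH2Cl2, 0 to 50 °C; then ice, 2 M HCl
Reagents that add atoms: butanoyl chloride, CCCC(Cl)=O
Why: Friedel–Crafts acylation of the threefold-symmetric, strongly activated arene, in which all ring carbons are equivalent and the aluminium chelate of the first aryl ketone deactivates the ring against a second acylation.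

Step 2
Reactants: 2 2,4,6-trihydroxybutyrophenone
Product: 3 2,6-dihydroxy-4-(methoxymethoxy)butyrophenone
Conditions: MOMCl (1.0 equiv, slow addition), i-Pr2NEt (1.1 equiv), CH2Cl2, −10 to 0 °C
Reagents that add atoms: chloromethyl methyl ether, COCCl
Why: Base-mediated O-alkylation (acetal ether formation) should go to the para hydroxyl, which is the most acidic one (its anion is a vinylogous carboxylate) and is neither hindered by nor hydrogen-bonded to the butyryl group, while the limiting amount of MOMCl keeps bis-etherification low.

Step 3
Reactants: 3 2,6-dihydroxy-4-(methoxymethoxy)butyrophenone; 4 3-methylbut-2-enal (prenal)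
Product: 6 8-butyryl-7-hydroxy-5-(methoxymethoxy)-2,2-dimethyl-2H-chromene, via ortho-quinone methide dienone 5 (not isolated)
Conditions: 4 (1.2 equiv, added in portions), ethylenediammonium diacetate (20 mol%), PhMe, 100 °C
Reagents that add atoms: none
Why: The diammonium acetate turns 4 into its iminium ion, which is attacked by ring carbon C3 of 3 (flanked by the free C2 hydroxyl and the C4 acetal ether, C5 being its mirror image), and loss of the amine leaves dienone 5, a 1-oxatriene O=C2–C3=CH–CH=CMe2; this condensation makes the future C4a–C4 bond. A thermal disrotatory oxa-6π electrocyclisation of 5 then joins the dienone oxygen to the dimethylated terminus (O1–C2), closing the 2H-pyran ring in a pericyclic, formally 6-endo mode and restoring the aromatic sextet, which pulls the sequence forward. The closest known reaction type is the amine- or ethylenediammonium-diacetate-mediated formal [3+3] chromenylation of resorcinols and acylphloroglucinols with α,β-unsaturated aldehydes. No stereocentre arises, because the ring-closing terminus C2 carries two methyl groups. The step needs closure through the oxygen beside the butyryl carbon and not through the para oxygen, and it needs to stop after one annulation: the para oxygen is an acetal ether that cannot become the dienone carbonyl, and the mirror symmetry of 3 makes both free carbons and both free hydroxyls equivalent, so only one chromene can form. After the first closure the single remaining hydroxyl is locked in the hydrogen bond to the butyryl carbonyl, so a second condensation should be much slower, and the small excess of 4 holds the reaction at the mono-chromene.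

Step 4
Reactants: 6 8-butyryl-7-hydroxy-5-(methoxymethoxy)-2,2-dimethyl-2H-chromene
Product: 7 8-butyryl-5,7-dihydroxy-2,2-dimethyl-2H-chromene (1-(5,7-dihydroxy-2,2-dimethyl-2H-chromen-8-yl)butan-1-one)
Conditions: 3 M aq. HCl, MeOH, 45 °C
Reagents that add atoms: none
Why: Acid-catalysed solvolysis of the methoxymethyl acetal frees the C5 phenol, the chromene double bond on its acyl-deactivated ring and the aryl ketone should tolerate warm dilute methanolic HCl, and the acid is used before the acid-sensitive geranyl chain is present.

Step 5
Reactants: 7 8-butyryl-5,7-dihydroxy-2,2-dimethyl-2H-chromene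
Product: 8 8-butyryl-6-[(dimethylamino)methyl]-5,7-dihydroxy-2,2-dimethyl-2H-chromene
Conditions: 37% aq. CH2O (1.1 equiv) premixed with 40% aq. Me2NH (1.3 equiv), EtOH, 0 °C to rt
Reagents that add atoms: formaldehyde, C=O; dimethylamine, CNC
Why: Phenolic Mannich reaction, in which C6 is the only unsubstituted ring carbon and lies between two hydroxyls, so the premixed aminomethylating agent can react only there, and premixing keeps free formaldehyde and hence methylene-bridged homodimer low.

Step 6
Reactants: 9 2-methylphloroglucinol (2-methylbenzene-1,3,5-triol)
Product: 10 2,4,6-trihydroxy-3-methylacetophenone (1-(2,4,6-trihydroxy-3-methylphenyl)ethan-1-one)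
Conditions: AcCl (1.05 equiv), AlCl3 (3.5 equiv), PhNO2–CH2Cl2, 0 °C to rt; then ice, 2 M HCl
Reagents that add atoms: acetyl chloride, CC(Cl)=O
Why: Friedel–Crafts acylation, in which the two unsubstituted ring carbons of 9 are mirror images so that only one monoketone can form, and chelation of the product to aluminium stops a second acylation.

Step 7
Reactants: 11 geraniol ((2E)-3,7-dimethylocta-2,6-dien-1-ol)
Product: 12 geranyl methyl carbonate ((2E)-3,7-dimethylocta-2,6-dien-1-yl methyl carbonate)
Conditions: ClCO2Me (1.3 equiv), pyridine (2.0 equiv), CH2Cl2, 0 °C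
Reagents that add atoms: methyl chloroformate, COC(Cl)=O
Why: O-acylation of the primary allylic alcohol (carbonate formation) does not involve the C2=C3 double bond, so the E geometry is carried over unchanged.

Step 8
Reactants: 10 2,4,6-trihydroxy-3-methylacetophenone; 12 geranyl methyl carbonate
Product: 13 (4R)-2-acetyl-4-[(2E)-3,7-dimethylocta-2,6-dien-1-yl]-3,5-dihydroxy-4-methylcyclohexa-2,5-dien-1-one
Conditions: Pd2(dba)3·CHCl3 (2.5 mol%), DACH-phenyl ligand [trans-N,N′-bis(2-diphenylphosphanylbenzoyl)cyclohexane-1,2-diamine, 7.5 mol%; the enantiomer that gives (4R)-13, the sense to be established in a pilot run], 10 (1.2 equiv), 1,4-dioxane, rt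
Reagents that add atoms: none
Why: Proposed new method: zerovalent palladium ionises 12 with loss of CO2 to a cationic π-geranyl complex of divalent palladium and methoxide, which deprotonates 10. The ambident phloroglucinolate attacks the unsubstituted allyl terminus from outside the metal through its methyl-bearing ring carbon (C3 of 10, C4 of 13), giving the linear E-geranyl product. The chiral pocket of the ligand distinguishes the two enantiotopic faces of that carbon, whose flanks differ as an acetyl-chelated oxygen and an open one, and so sets the quaternary stereocentre under catalyst control. O-geranyl ethers formed on the way are re-ionised by the catalyst and funnel to the C-bonded product. The closest known reaction types are the palladium-catalysed asymmetric allylic dearomatisation of substituted 2-naphthols with this ligand family (Tsuji–Trost allylation) and the non-asymmetric palladium-catalysed dearomative allylation of acylphloroglucinols.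

Step 9
Reactants: 8 8-butyryl-6-[(dimethylamino)methyl]-5,7-dihydroxy-2,2-dimethyl-2H-chromene; 13 (4R)-2-acetyl-4-geranyl-3,5-dihydroxy-4-methylcyclohexa-2,5-dien-1-one
Product: 15 (4R)-2-acetyl-6-[(8-butanoyl-5,7-dihydroxy-2,2-dimethyl-2H-chromen-6-yl)methyl]-4-[(2E)-3,7-dimethylocta-2,6-dien-1-yl]-3,5-dihydroxy-4-methylcyclohexa-2,5-dien-1-one (the target), via ortho-quinone methide 14 (not isolated)
Conditions: 1,4-dioxane, 70–80 °C, N2 stream
Reagents that add atoms: none
Why: Alkylation of a cyclic β-triketone C–H acid by a phenolic Mannich base, in which the acidic enol of 13 protonates the amine of 8, dimethylamine is expelled to give 14, and the only ring CH of 13 (C6) adds to the exocyclic methylene in a Michael addition that re-aromatises the chromene ring; the quaternary stereocentre bears no hydrogen and is untouched, and cross-coupling is favoured because 8 has no free ring carbon with which to capture its own quinone methide.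

Compound list
1 | phloroglucinol (benzene-1,3,5-triol) | Oc1cc(O)cc(O)c1 | starting material
2 | 2,4,6-trihydroxybutyrophenone | CCCC(=O)c1c(O)cc(O)cc1O | intermediate
3 | 2,6-dihydroxy-4-(methoxymethoxy)butyrophenone | CCCC(=O)c1c(O)cc(OCOC)cc1O | intermediate
4 | 3-methylbut-2-enal (prenal) | CC(C)=CC=O | starting material
5 | (6Z)-2-butanoyl-3-hydroxy-5-(methoxymethoxy)-6-(3-methylbut-2-en-1-ylidene)cyclohexa-2,4-dien-1-one (ortho-quinone methide dienone) | CCCC(=O)C1=C(O)C=C(OCOC)/C(=C/C=C(C)C)C1=O | intermediate (not isolated)
6 | 8-butyryl-7-hydroxy-5-(methoxymethoxy)-2,2-dimethyl-2H-chromene | CCCC(=O)c1c(O)cc(OCOC)c2c1OC(C)(C)C=C2 | intermediate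
7 | 8-butyryl-5,7-dihydroxy-2,2-dimethyl-2H-chromene | CCCC(=O)c1c(O)cc(O)c2c1OC(C)(C)C=C2 | intermediate
8 | 8-butyryl-6-[(dimethylamino)methyl]-5,7-dihydroxy-2,2-dimethyl-2H-chromene | CCCC(=O)c1c(O)c(CN(C)C)c(O)c2c1OC(C)(C)C=C2 | intermediate
9 | 2-methylphloroglucinol (2-methylbenzene-1,3,5-triol) | Cc1c(O)cc(O)cc1O | starting material
10 | 2,4,6-trihydroxy-3-methylacetophenone | CC(=O)c1c(O)cc(O)c(C)c1O | intermediate
11 | geraniol ((2E)-3,7-dimethylocta-2,6-dien-1-ol) | OC/C=C(\C)CCC=C(C)C | starting material
12 | geranyl methyl carbonate | COC(=O)OC/C=C(\C)CCC=C(C)C | intermediate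
13 | (4R)-2-acetyl-4-[(2E)-3,7-dimethylocta-2,6-dien-1-yl]-3,5-dihydroxy-4-methylcyclohexa-2,5-dien-1-one | CC(=O)C1=C(O)[C@](C)(C/C=C(\C)CCC=C(C)C)C(O)=CC1=O | intermediate
14 | 8-butanoyl-7-hydroxy-2,2-dimethyl-6-methylidene-2H-chromen-5(6H)-one (ortho-quinone methide) | CCCC(=O)C1=C(O)C(=C)C(=O)C2=C1OC(C)(C)C=C2 | intermediate (not isolated)
15 | (4R)-2-acetyl-6-[(8-butanoyl-5,7-dihydroxy-2,2-dimethyl-2H-chromen-6-yl)methyl]-4-[(2E)-3,7-dimethylocta-2,6-dien-1-yl]-3,5-dihydroxy-4-methylcyclohexa-2,5-dien-1-one | CCCC(=O)c1c(O)c(CC2=C(O)[C@@](C)(C/C=C(\C)CCC=C(C)C)C(O)=C(C(C)=O)C2=O)c(O)c2c1OC(C)(C)C=C2 | target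

Total step count: 9.
Longest linear sequence: 6 steps (1, 2, 3, 4, 5, 9). Steps 6 and 8 form the filicinic branch and step 7 supplies the carbonate.

Steps most likely to fail

1. Step 8 (proposed new method). What may go wrong:
- poor discrimination of the two faces of the methyl-bearing carbon by the catalyst;
- geranylation at the unsubstituted ring carbon with re-aromatisation, or at oxygen;
- a second geranylation of the acidic product;
- erosion of the E geometry by syn–anti isomerisation of the allyl complex.

Fallback with known chemistry, setting out from 10: alkoxide-mediated alkylative dearomatisation with commercial geranyl bromide (NaOMe, MeOH, 0 °C to rt) should give the racemic geranylated acetylfilicinic acid F1. It is separated from the aromatic C-geranyl isomer by its much higher acidity (bicarbonate extraction) and by chromatography. Preparative HPLC on a polysaccharide carbamate chiral stationary phase with an acidified eluent then delivers 13 and leaves the (4S)-enantiomer F2. The configuration is assigned by ECD or X-ray analysis, and the route is rejoined at 13.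

2. Step 3 (key step). What may go wrong:
- slow condensation at the acyl-deactivated ring while the enal condenses with itself;
- over-reaction to a bis-pyran.

Fallback, setting out from 3: copper-catalysed O-alkylation of one of the two equivalent hydroxyls with 3-chloro-3-methylbut-1-yne (CuCl2·2H2O cat., DBU, MeCN, 0 °C) should give the aryl 1,1-dimethylpropargyl ether F3. Heating F3 in xylene at 140 °C starts an aromatic Claisen rearrangement. This can only go to the free ortho carbon, because the other ortho carbon bears the butyryl group, and gives the ortho-allenyl phenol F4. A [1,5]-hydrogen shift then leads to dienone 5, which closes as in the main route, so the fallback comes back at 6.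

3. Step 9 (final coupling). What may go wrong:
- reversible retro-Michael cleavage of the new methylene bridge under the released amine, which scrambles the halves into symmetrical dimers;
- sluggish quinone methide formation from the chelated Mannich base.

Fallback, setting out from 13 and 7, with the roles of the halves reversed: 13 is aminomethylated at C6 (CH2O, Me2NH, EtOH, 0 °C) to the Mannich base of the filicinic half F5. F5 should lose dimethylamine near room temperature to the methylidene trione F6, a much stronger Michael acceptor. F6 is captured by C6 of chromene diol 7 (1,4-dioxane, rt to 40 °C), so the fallback comes back at 15.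

Further compounds
F1 | step 8 | racemic 2-acetyl-4-[(2E)-3,7-dimethylocta-2,6-dien-1-yl]-3,5-dihydroxy-4-methylcyclohexa-2,5-dien-1-one | CC(=O)C1=C(O)C(C)(C/C=C(\C)CCC=C(C)C)C(O)=CC1=O
F2 | step 8 | (4S)-2-acetyl-4-[(2E)-3,7-dimethylocta-2,6-dien-1-yl]-3,5-dihydroxy-4-methylcyclohexa-2,5-dien-1-one | CC(=O)C1=C(O)[C@@](C)(C/C=C(\C)CCC=C(C)C)C(O)=CC1=O
F3 | step 3 | 1-{2-hydroxy-4-(methoxymethoxy)-6-[(2-methylbut-3-yn-2-yl)oxy]phenyl}butan-1-one | CCCC(=O)c1c(O)cc(OCOC)cc1OC(C)(C)C#C
F4 | step 3 | 1-[2,6-dihydroxy-4-(methoxymethoxy)-3-(3-methylbuta-1,2-dien-1-yl)phenyl]butan-1-one | CCCC(=O)c1c(O)cc(OCOC)c(C=C=C(C)C)c1O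
F5 | step 9 | (4R)-2-acetyl-6-[(dimethylamino)methyl]-4-[(2E)-3,7-dimethylocta-2,6-dien-1-yl]-3,5-dihydroxy-4-methylcyclohexa-2,5-dien-1-one | CC(=O)C1=C(O)[C@](C)(C/C=C(\C)CCC=C(C)C)C(O)=C(CN(C)C)C1=O
F6 | step 9 | 2-acetyl-4-[(2E)-3,7-dimethylocta-2,6-dien-1-yl]-3-hydroxy-4-methyl-6-methylidenecyclohex-2-ene-1,5-dione (same spatial arrangement at C4 as in 13; the descriptor becomes 4S because C5 is now a carbonyl carbon) | CC(=O)C1=C(O)[C@](C)(C/C=C(\C)CCC=C(C)C)C(=O)C(=C)C1=O
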